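**Retrosynthetic overview**

1. Feature: in ring A the oxygens on C4 (OMe) and C6 (OH) are 1,3-related across C5–H and the carboxyl sits on C1 next to C6, the pattern of a 2-carboxycyclohexane-1,3-dione; C3 carries the ring B oxygen and C2 the pentyl group, so ring A is made last, saturated, and then aromatised.
2. Ring A is cut at C1–C2 (Michael) and C5–C6 (Claisen) into dibenzyl malonate and a 3-(aryloxy)non-3-en-2-one whose α-carbon (future C3) already holds the ring B oxygen.
3. The enone comes from the ring B phenol by rhodium carbenoid O–H insertion (C3–O made on an sp3 carbon, no coupling on an arene) and Horner–Wadsworth–Emmons olefination with hexanal (C2=C3).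
4. Ring B is a bought arene (2,4,6-trihydroxybenzoic acid): tert-butyl ester, 4-O-benzyl ether, monotriflate, Heck reaction with pent-1-en-3-ol.
5. Ring order: ring B preformed, ring A closed in step 7 and dehydrogenated in step 8; then tert-butyl ester cleavage, double O-methylation and hydrogenolysis.

Key step: step 7

Remarks on the chemistry
- ArB = 5-(benzyloxy)-2-(tert-butoxycarbonyl)-3-(3-oxopentyl)phenyl (ring B, bonded through its C1).
- The ring B carboxyl is carried as a tert-butyl ester up to step 9. An ordinary alkyl ester ortho to the ether oxygen would be open to five-membered Dieckmann (coumaranone) closure by any carbanion at the aryloxy-bearing carbon in steps 6 and 7, and to indanone closure by the side-chain ketone enolate. The di-ortho-substituted tert-butyl ester is inert to both, so the side-chain ketone is carried free. The ring A carboxyl comes from dibenzyl malonate and stays a benzyl ester until the last step.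
- Assumption: the olefination of step 6 is taken to give mainly the (Z)-enone; the (E)-isomer would serve equally, since C2 and C3 end as aromatic carbons. Compounds 5, 6, 9, 13, 14 and 15 are racemates or stereoisomer mixtures of no consequence.

**Route**

Step 1
Reactants: 1 2,4,6-trihydroxybenzoic acid
Product: 2 tert-butyl 2,4,6-trihydroxybenzoate
Conditions: O-tert-butyl-N,N'-diisopropylisourea (3 equiv), THF, rt
Reagents that add atoms: O-tert-butyl-N,N'-diisopropylisourea, CC(C)N=C(NC(C)C)OC(C)(C)C
Why: Isourea esterification: only the strongly acidic carboxyl protonates the isourea and its carboxylate takes up the tert-butyl group, at a temperature at which the acid should not decarboxylate and the phenols are not alkylated.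

Step 2
Reactants: 2 tert-butyl 2,4,6-trihydroxybenzoate
Product: 3 tert-butyl 4-(benzyloxy)-2,6-dihydroxybenzoate
Conditions: BnOH (1.05 equiv), PPh3, DIAD, THF, 0 °C to rt
Reagents that add atoms: benzyl alcohol, OCc1ccccc1
Why: Mitsunobu etherification takes the most acidic hydroxyl, the one para to the ester, while the two ortho hydroxyls are hydrogen-bonded to the ester and should stay free.

Step 3
Reactants: 3 tert-butyl 4-(benzyloxy)-2,6-dihydroxybenzoate
Product: 4 tert-butyl 4-(benzyloxy)-2-hydroxy-6-[(trifluoromethanesulfonyl)oxy]benzoate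
Conditions: Tf2O (1.05 equiv), pyridine, CH2Cl2, −20 to 0 °C
Reagents that add atoms: trifluoromethanesulfonic anhydride, O=S(=O)(OS(=O)(=O)C(F)(F)F)C(F)(F)F
Why: O-Sulfonylation of one of two equivalent phenols; the first triflate withdraws electrons and leaves the remaining hydroxyl chelated to the carbonyl oxygen, too poor a nucleophile for a second sulfonylation at this temperature.

Step 4
Reactants: 4 tert-butyl 4-(benzyloxy)-2-hydroxy-6-[(trifluoromethanesulfonyl)oxy]benzoate; 5 pent-1-en-3-ol (racemic)
Product: 7 tert-butyl 4-(benzyloxy)-2-hydroxy-6-(3-oxopentyl)benzoate, via enol 6 (not isolated)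
Conditions: Pd(OAc)2 (5 mol %), LiCl, Bu4NCl, NaHCO3, DMF, 80 °C
Reagents that add atoms: none
Why: Heck reaction of an allylic alcohol under Jeffery conditions: chloride keeps the arylpalladium on the neutral pathway so the aryl group goes to the terminal alkene carbon, β-hydride elimination towards the carbinol gives enol 6, and its tautomerisation delivers the saturated ketone.

Step 5
Reactants: 7 tert-butyl 4-(benzyloxy)-2-hydroxy-6-(3-oxopentyl)benzoate; 8 dimethyl (1-diazo-2-oxopropyl)phosphonate
Product: 9 tert-butyl 4-(benzyloxy)-2-{[1-(dimethoxyphosphoryl)-2-oxopropyl]oxy}-6-(3-oxopentyl)benzoate (racemic)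
Conditions: Rh2(OAc)4 (2 mol %), toluene, 90 °C, slow addition of 8
Reagents that add atoms: none
Why: Rhodium carbenoid O–H insertion into the phenol, which should outrun reaction at the ketone, the benzyl ether or the arene; the new stereocentre is racemic and disappears in step 6.

Step 6
Reactants: 9 tert-butyl 4-(benzyloxy)-2-{[1-(dimethoxyphosphoryl)-2-oxopropyl]oxy}-6-(3-oxopentyl)benzoate; 10 hexanal
Product: 11 tert-butyl 4-(benzyloxy)-2-{[(3Z)-2-oxonon-3-en-3-yl]oxy}-6-(3-oxopentyl)benzoate
Conditions: LiCl, DBU, MeCN, 0 °C to rt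
Reagents that add atoms: none
Why: Horner–Wadsworth–Emmons olefination under Masamune–Roush conditions: DBU with lithium chelation deprotonates only the carbon between P=O and C=O, and the aldehyde present throughout traps the stabilised anion far faster than the side-chain ketone could; no stereocentre is formed and the alkene geometry is immaterial.

Step 7
Reactants: 11 tert-butyl 4-(benzyloxy)-2-{[(3Z)-2-oxonon-3-en-3-yl]oxy}-6-(3-oxopentyl)benzoate; 12 dibenzyl malonate
Product: 14 benzyl 3-(ArB-oxy)-4,6-dioxo-2-pentylcyclohexane-1-carboxylate as a mixture of diastereomers and enol forms, via Michael adduct 13 (not isolated)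
Conditions: tBuOK (1.2 equiv), THF, 0 °C to 60 °C; then 1 M HCl
Reagents that add atoms: none
Why: The potassium enolate of 12 adds to the β-carbon of 11 (Michael, C1–C2), proton transfer leaves adduct 13 as its malonate anion, and the small equilibrium share of methyl ketone enolate attacks a benzyl ester carbonyl (Claisen, C5–C6) with loss of benzyl alkoxide, the product being drawn off as its β-diketone enolate until the acid quench. The closest known reaction is the alkoxide-mediated Michael–Dieckmann annulation of malonates with alk-3-en-2-ones to 6-alkyl-2,4-dioxocyclohexanecarboxylates, here run on an α-aryloxy enone. Ring A closes in the 6-exo-trig mode, enolate carbon C5 attacking the ester carbonyl carbon that becomes C6. The new sp3 centres C1, C2 and C3 are set without control and need none, since all three become aromatic carbons in step 8. The step needs conjugate rather than carbonyl addition, which the soft, stabilised malonate anion and the reversibility of its 1,2-addition provide, and closure through the methyl group, which is secured because the more acidic enolate at C3 can reach a malonate ester only through a four-membered ring and finds the ring B carbonyl, five atoms away, shut off as a di-ortho-substituted tert-butyl ester. The same ester denies the side-chain ketone enolate an indanone closure, so that ketone is carried unprotected.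

Step 8
Reactants: 14 benzyl 3-(ArB-oxy)-4,6-dioxo-2-pentylcyclohexane-1-carboxylate
Product: 16 benzyl 3-(ArB-oxy)-4,6-dihydroxy-2-pentylbenzoate, via bromo dione 15 (not isolated)
Conditions: CuBr2 (2.1 equiv), LiBr, MeCN, 0 °C to rt
Reagents that add atoms: none
Why: CuBr2 (divalent copper) brominates the enolised β-dicarbonyl at C5 to give 15, whose bis-enol loses HBr in a 1,4-sense to the benzenoid ring, the known CuBr2/LiBr aromatisation of cyclohexenones and cyclohexane-1,3-diones; the simple side-chain ketone enolises far more slowly, and any tert-butyl ester lost to the HBr formed would only anticipate step 9.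

Step 9
Reactants: 16 benzyl 3-(ArB-oxy)-4,6-dihydroxy-2-pentylbenzoate
Product: 17 4-(benzyloxy)-2-{3-[(benzyloxy)carbonyl]-4,6-dihydroxy-2-pentylphenoxy}-6-(3-oxopentyl)benzoic acid
Conditions: TFA, CH2Cl2, thioanisole (cation scavenger), 0 °C to rt
Reagents that add atoms: none
Why: Acidolysis of the tert-butyl ester by alkyl–oxygen cleavage (tert-butyl cation lost as isobutene, the scavenger guarding the electron-rich rings) should leave the benzyl ester, the benzyl ether and the ketone untouched.

Step 10
Reactants: 17 4-(benzyloxy)-2-{3-[(benzyloxy)carbonyl]-4,6-dihydroxy-2-pentylphenoxy}-6-(3-oxopentyl)benzoic acid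
Product: 18 benzyl 3-[5-(benzyloxy)-2-(methoxycarbonyl)-3-(3-oxopentyl)phenoxy]-6-hydroxy-4-methoxy-2-pentylbenzoate
Conditions: MeI (2.3 equiv), K2CO3, acetone, rt
Reagents that add atoms: iodomethane, CI
Why: Williamson-type alkylation of the ring B carboxylate and of the free C4 phenoxide of ring A; the C6 hydroxyl is hydrogen-bonded to the benzyl ester carbonyl, far less acidic and nucleophilic, and should be left alone by carbonate in acetone at room temperature.

Step 11
Reactants: 18 benzyl 3-[5-(benzyloxy)-2-(methoxycarbonyl)-3-(3-oxopentyl)phenoxy]-6-hydroxy-4-methoxy-2-pentylbenzoate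
Product: 19 epiphorellic acid 2
Conditions: H2 (1 atm), Pd/C, EtOAc, rt
Reagents that add atoms: none
Why: Hydrogenolysis cleaves the benzyl ester and the benzyl ether while the diaryl ether, the methyl ester and the non-benzylic ketone are not reduced, and the β-resorcylic acid is set free without acid or heat, so it should not decarboxylate.

**Compound list**

1 | 2,4,6-trihydroxybenzoic acid | OC(=O)c1c(O)cc(O)cc1O | starting material
2 | tert-butyl 2,4,6-trihydroxybenzoate | CC(C)(C)OC(=O)c1c(O)cc(O)cc1O | intermediate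
3 | tert-butyl 4-(benzyloxy)-2,6-dihydroxybenzoate | CC(C)(C)OC(=O)c1c(O)cc(OCc2ccccc2)cc1O | intermediate
4 | tert-butyl 4-(benzyloxy)-2-hydroxy-6-[(trifluoromethanesulfonyl)oxy]benzoate | CC(C)(C)OC(=O)c1c(O)cc(OCc2ccccc2)cc1OS(=O)(=O)C(F)(F)F | intermediate
5 | pent-1-en-3-ol (racemic) | C=CC(O)CC | starting material
6 | tert-butyl 4-(benzyloxy)-2-hydroxy-6-(3-hydroxypent-2-en-1-yl)benzoate (enol, not isolated) | CCC(O)=CCc1cc(OCc2ccccc2)cc(O)c1C(=O)OC(C)(C)C | intermediate
7 | tert-butyl 4-(benzyloxy)-2-hydroxy-6-(3-oxopentyl)benzoate | CCC(=O)CCc1cc(OCc2ccccc2)cc(O)c1C(=O)OC(C)(C)C | intermediate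
8 | dimethyl (1-diazo-2-oxopropyl)phosphonate | CC(=O)C(=[N+]=[N-])P(=O)(OC)OC | starting material
9 | tert-butyl 4-(benzyloxy)-2-{[1-(dimethoxyphosphoryl)-2-oxopropyl]oxy}-6-(3-oxopentyl)benzoate (racemic) | CCC(=O)CCc1cc(OCc2ccccc2)cc(OC(C(C)=O)P(=O)(OC)OC)c1C(=O)OC(C)(C)C | intermediate
10 | hexanal | CCCCCC=O | starting material
11 | tert-butyl 4-(benzyloxy)-2-{[(3Z)-2-oxonon-3-en-3-yl]oxy}-6-(3-oxopentyl)benzoate | CCCCC/C=C(\Oc1cc(OCc2ccccc2)cc(CCC(=O)CC)c1C(=O)OC(C)(C)C)C(C)=O | intermediate
12 | dibenzyl malonate | O=C(CC(=O)OCc1ccccc1)OCc1ccccc1 | starting material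
13 | dibenzyl 2-{3-[5-(benzyloxy)-2-(tert-butoxycarbonyl)-3-(3-oxopentyl)phenoxy]-2-oxononan-4-yl}propanedioate (diastereomer mixture, not isolated) | CCCCCC(C(Oc1cc(OCc2ccccc2)cc(CCC(=O)CC)c1C(=O)OC(C)(C)C)C(C)=O)C(C(=O)OCc1ccccc1)C(=O)OCc1ccccc1 | intermediate
14 | benzyl 3-[5-(benzyloxy)-2-(tert-butoxycarbonyl)-3-(3-oxopentyl)phenoxy]-4,6-dioxo-2-pentylcyclohexane-1-carboxylate (diastereomer and enol mixture) | CCCCCC1C(Oc2cc(OCc3ccccc3)cc(CCC(=O)CC)c2C(=O)OC(C)(C)C)C(=O)CC(=O)C1C(=O)OCc1ccccc1 | intermediate
15 | benzyl 3-[5-(benzyloxy)-2-(tert-butoxycarbonyl)-3-(3-oxopentyl)phenoxy]-5-bromo-4,6-dioxo-2-pentylcyclohexane-1-carboxylate (not isolated) | CCCCCC1C(Oc2cc(OCc3ccccc3)cc(CCC(=O)CC)c2C(=O)OC(C)(C)C)C(=O)C(Br)C(=O)C1C(=O)OCc1ccccc1 | intermediate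
16 | benzyl 3-[5-(benzyloxy)-2-(tert-butoxycarbonyl)-3-(3-oxopentyl)phenoxy]-4,6-dihydroxy-2-pentylbenzoate | CCCCCc1c(Oc2cc(OCc3ccccc3)cc(CCC(=O)CC)c2C(=O)OC(C)(C)C)c(O)cc(O)c1C(=O)OCc1ccccc1 | intermediate
17 | 4-(benzyloxy)-2-{3-[(benzyloxy)carbonyl]-4,6-dihydroxy-2-pentylphenoxy}-6-(3-oxopentyl)benzoic acid | CCCCCc1c(Oc2cc(OCc3ccccc3)cc(CCC(=O)CC)c2C(=O)O)c(O)cc(O)c1C(=O)OCc1ccccc1 | intermediate
18 | benzyl 3-[5-(benzyloxy)-2-(methoxycarbonyl)-3-(3-oxopentyl)phenoxy]-6-hydroxy-4-methoxy-2-pentylbenzoate | CCCCCc1c(Oc2cc(OCc3ccccc3)cc(CCC(=O)CC)c2C(=O)OC)c(OC)cc(O)c1C(=O)OCc1ccccc1 | intermediate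
19 | epiphorellic acid 2, 6-hydroxy-3-[5-hydroxy-2-(methoxycarbonyl)-3-(3-oxopentyl)phenoxy]-4-methoxy-2-pentylbenzoic acid | CCCCCc1c(Oc2cc(O)cc(CCC(=O)CC)c2C(=O)OC)c(OC)cc(O)c1C(=O)O | target

**Step count**

Total: 11 steps. Longest linear sequence: 11 steps (from 1; compounds 5, 8, 10 and 12 are bought).

**Steps most likely to fail**

1. Step 7. Conjugate addition to the donor-substituted, sterically shielded enone may be slower than base-induced loss of the enone (γ-deprotonation to a deconjugated enol ether, retro-Michael), so that too little adduct reaches the Claisen stage. Fallback, setting out from 11 and 12: the Michael bond is made under Lewis acid instead of base. Dibenzyl malonate 12 is converted with TMSOTf and Et3N into its O-silyl ketene acetal, benzyl 3-(benzyloxy)-3-[(trimethylsilyl)oxy]prop-2-enoate F1. A chelating Lewis acid (MgBr2·OEt2 or Cu(OTf)2), held between the carbonyl and aryloxy oxygens of 11, activates the enone for a Mukaiyama–Michael addition at low temperature. This should give the silyl enol ether dibenzyl 2-{3-(ArB-oxy)-2-[(trimethylsilyl)oxy]non-2-en-4-yl}propanedioate F2, hydrolysed on work-up to adduct 13. The isolated 13 is then closed in a separate Claisen step with tBuOK, and the route is rejoined at 14.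

2. Step 5. The hydrogen-bonded, ortho-flanked phenol may attack the carbenoid too slowly, so that the carbenoid is spent in Wolff rearrangement, dimerisation or attack on the electron-rich arene. Fallback, setting out from 7: the ether bond is made by SN2 opening of an epoxy ketone. Commercial non-3-en-2-one is epoxidised with H2O2 and NaOH to trans-3,4-epoxynonan-2-one F3. The phenoxide of 7 (Cs2CO3, DMF) opens F3 at the carbon α to the carbonyl, as phenoxides and thiolates do with α,β-epoxy ketones, to give tert-butyl 4-(benzyloxy)-2-[(4-hydroxy-2-oxononan-3-yl)oxy]-6-(3-oxopentyl)benzoate F4. Mesylation (MsCl, Et3N) gives tert-butyl 4-(benzyloxy)-2-({4-[(methanesulfonyl)oxy]-2-oxononan-3-yl}oxy)-6-(3-oxopentyl)benzoate F5, which eliminates under the same base to enone 11. Steps 5 and 6 are bypassed and the route is rejoined at 11.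

3. Step 8. Electrophilic bromine may go on to substitute the very electron-rich C5 position of the new resorcinol ring or ring B, and the HBr released may promote loss of the ring B phenol from C3 of the dienol. Fallback, setting out from 14: a halogen-free dehydrogenation by hydride abstraction. TMSOTf (2.1 equiv) and Et3N at −78 °C silylate the acidic dione and β-keto ester sites ahead of the simple ketone, giving benzyl 5-(ArB-oxy)-6-pentyl-2,4-bis[(trimethylsilyl)oxy]cyclohexa-1,3-diene-1-carboxylate F6. DDQ aromatises this cyclohexadiene at room temperature to benzyl 3-(ArB-oxy)-2-pentyl-4,6-bis[(trimethylsilyl)oxy]benzoate F7. Aqueous citric acid removes the aryl silyl ethers, and the route is rejoined at 16.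

**Further compounds**

F1 | step 7 | benzyl 3-(benzyloxy)-3-[(trimethylsilyl)oxy]prop-2-enoate | C[Si](C)(C)OC(OCc1ccccc1)=CC(=O)OCc1ccccc1
F2 | step 7 | dibenzyl 2-{3-[5-(benzyloxy)-2-(tert-butoxycarbonyl)-3-(3-oxopentyl)phenoxy]-2-[(trimethylsilyl)oxy]non-2-en-4-yl}propanedioate | CCCCCC(C(Oc1cc(OCc2ccccc2)cc(CCC(=O)CC)c1C(=O)OC(C)(C)C)=C(C)O[Si](C)(C)C)C(C(=O)OCc1ccccc1)C(=O)OCc1ccccc1
F3 | step 5 | trans-3,4-epoxynonan-2-one (racemic, one enantiomer drawn) | CC(=O)[C@@H]1O[C@H]1CCCCC
F4 | step 5 | tert-butyl 4-(benzyloxy)-2-[(4-hydroxy-2-oxononan-3-yl)oxy]-6-(3-oxopentyl)benzoate (racemic, relative configuration immaterial) | CCCCCC(O)C(Oc1cc(OCc2ccccc2)cc(CCC(=O)CC)c1C(=O)OC(C)(C)C)C(C)=O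
F5 | step 5 | tert-butyl 4-(benzyloxy)-2-({4-[(methanesulfonyl)oxy]-2-oxononan-3-yl}oxy)-6-(3-oxopentyl)benzoate | CCCCCC(OS(C)(=O)=O)C(Oc1cc(OCc2ccccc2)cc(CCC(=O)CC)c1C(=O)OC(C)(C)C)C(C)=O
F6 | step 8 | benzyl 5-[5-(benzyloxy)-2-(tert-butoxycarbonyl)-3-(3-oxopentyl)phenoxy]-6-pentyl-2,4-bis[(trimethylsilyl)oxy]cyclohexa-1,3-diene-1-carboxylate | CCCCCC1C(Oc2cc(OCc3ccccc3)cc(CCC(=O)CC)c2C(=O)OC(C)(C)C)C(O[Si](C)(C)C)=CC(O[Si](C)(C)C)=C1C(=O)OCc1ccccc1
F7 | step 8 | benzyl 3-[5-(benzyloxy)-2-(tert-butoxycarbonyl)-3-(3-oxopentyl)phenoxy]-2-pentyl-4,6-bis[(trimethylsilyl)oxy]benzoate | CCCCCc1c(Oc2cc(OCc3ccccc3)cc(CCC(=O)CC)c2C(=O)OC(C)(C)C)c(O[Si](C)(C)C)cc(O[Si](C)(C)C)c1C(=O)OCc1ccccc1
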